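The data are calculated on assumed constants; the scatter is artificial.

A small level of gas in solution serves every flask below: the gas is held and refilled towards its saturation level of 2.6 mM, less than the 0.050 M of solid substrate, and you want the intermediate at the end of each flask.

| setting | ash | west | south-east | north-east | north-west |
|---|---|---|---|---|---|
| solid substrate | 0.050 M | 0.050 M | 0.050 M | 0.050 M | 0.050 M |
| partner | 10 equiv | 5.00 equiv | 5.00 equiv | 5.00 equiv | 5.00 equiv |
| gas | 2.6 mM (held) | 2.6 mM (held) | 2.6 mM (held) | 2.6 mM (held) | 2.6 mM (held) |
| temperature | −5 °C | −5 °C | −20 °C | 10 °C | −35 °C |
| remark | run made earlier |  |  |  |  |
| time |  | 2.5 d | 2.5 d | 2.5 d | 2.5 d |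

- ash (time / h: intermediate / %, product / %): 1.33: 1.4, 0.3; 2.50: 3.1, 0.3; 5.00: 7.9, 2.7; 10.0: 14.5, 6.2; 20.0: 24.8, 19.1

(readings scatter by 1 percentage point)

- at the start none of the solid substrate is in solution
- at the start none of the gas is in solution
- what has only dissolved of solid substrate counts as not reacted
- a reading or a percentage of product counts all its forms, free or not
- the earlier runs do not show what temperature does; that part of a forecast is a guess

- the best flask by amount of intermediate, in percent of the solid substrate charged; "all alike" if 1.5 percentage points covers them all (west / south-east / north-east / north-west / all alike)
- amount of intermediate at the end, in percent of the solid substrate charged, west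
- amount of intermediate at the end, in percent of the solid substrate charged, south-east
- amount of intermediate at the end, in percent of the solid substrate charged, north-east
- amount of intermediate at the end, in percent of the solid substrate charged, north-west

1. The bench rule is this: with a steady feed and a drain proportional to the intermediate, the intermediate climbs to the level where the two match, a steady state, and stays there. Between 10.0 h and 20.0 h in ash, intermediate plus product grows by a feed of 0.0232 /h (share of the charge). Product grows by a drain of 0.0656 /h on the mean intermediate. Both are readings and carry the scatter.

2. For west I assume that half the partner gives half the feed, and that the drain stays, since I take it as intermediate meeting gas. Feed over drain is then 17.7%. Call this the ceiling: the level of intermediate at which what arrives equals what leaves. West runs 2.5 d, longer than the climb time 15.2 h, so west has time to reach it.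

3. The first border is the solid. In west, feed times time is 69.6% of the charge, below the whole, so I expect the feed to last.

4. The second border is the gas. Product formation in ash, at one gas per product, uses the amount in a saturated solution in 4.03 h, less than the 10.0 h between those readings, so the refilling has to keep up with it. So the drain I read belongs to whatever gas level ash had. I expect west to hold more gas and drain faster, so I commit to a little under the ceiling.

5. Temperature is a guess. I expect the colder flasks to be still climbing at the end and north-east to use up its solid early, so I pick west.

6. The forecast gives 27% (17% to 36%) for west, above my ceiling, with 14% for south-east, 7% for north-east and 4% for north-west, and it picks west: “West should be best, since it balances feed against over-reaction.”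

7. West gives 14.6%, more than south-east at 6.94%, north-east at 11.1% or north-west at 2.79%, and 3.1 percentage points under the ceiling.

    solid substrate ⇌ starting material, rate k1*(cs1 - [starting material]) while solid is left; crystals form when [starting material] > cs1 (solubility = 18.0 mM, k = 0.770 /h)
    starting material + partner → intermediate (k = 0.0340 /M/h, Ea = 55.0 kJ/mol)
    second reagent + intermediate → product (k = 17.0 /M/h, Ea = 59.0 kJ/mol)
    gas ⇌ second reagent, rate k4*(csat - [second reagent]) (kL = 0.310 /h)
    crystals ⇌ product, rate k5*(cs5 - [product]) while solid is left; crystals form when [product] > cs5 (solubility = 48.0 mM, k = 0.520 /h)
    (constants at −20 °C)

In west at the end, the second reagent, the gas in solution, stands at 8.88 × 10⁻⁴ M, below its saturation 2.6 mM. Now take the ash charge to the same time: its ceiling is 35.3%, its feed times time comes to 139% of the charge, past the whole, and it holds 24.2%.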